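The route rests on cutting the C9–C10 bond between the side-chain ketone carbonyl and the adjacent quaternary gem-dimethyl carbon, two centres that are both acceptors in polar terms. The key step unites a 1,2-dioxane aldehyde, in which the ring centres C3 and C6 and the exocyclic C2 are already set and a vinyl group masks the ester, with the N-acyloxyphthalimide of 2,2-dimethyl-6-oxoheptanoic acid by carbene-catalysed decarboxylative radical acylation. Umpolung of the aldehyde and decarboxylation of the acid should deliver the hindered α-quaternary 1,6-diketone in one metal-free operation that spares the O–O bond of the dioxane ring.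

Key step: step 12

Remark: atoms are numbered along the target chain (C1 ester carbon, C2, ring carbons C3–C6 with the O–O bridge between C3 and C6, side chain C7–C15 with ketones at C9 and C14 and the gem-dimethyl carbon C10); (R)-(−)-linalool and the (+)-α-pinene-derived borane are assumed to be used in high enantiomeric purity.

Step 1
Reactants: 1 (R)-(−)-linalool
Product: 3 (3R)-3,7-dimethyloct-6-ene-1,3-diol, via bis(9-BBN) adduct 2 (not isolated)
Conditions: 9-BBN (2.2 equiv), THF, 0 °C to rt; then NaOH, H2O2, 0 °C
Reagents that add atoms: hydrogen peroxide, OO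
Why: Hydroboration–oxidation, in which 9-BBN should add to the monosubstituted vinyl group far faster than to the trisubstituted alkene and place boron on the terminal carbon, so that the primary alcohol forms while the bought carbinol centre (future C6) is untouched.

Step 2
Reactants: 3 (3R)-3,7-dimethyloct-6-ene-1,3-diol
Product: 5 (2R)-2-methyl-2-(4-methylpent-3-en-1-yl)oxetane, via monotosylate 4 (not isolated)
Conditions: n-BuLi (1.0 equiv), THF, 0 °C; TsCl (1.0 equiv); n-BuLi (1.05 equiv), 0 to 60 °C
Reagents that add atoms: none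
Why: One-pot Williamson-type 4-exo-tet oxetane closure, in which the primary alkoxide is sulfonylated selectively and the tertiary alkoxide displaces the tosylate, so the tertiary C–O bond is never broken and the centre keeps its configuration.

Step 3
Reactants: 5 (2R)-2-methyl-2-(4-methylpent-3-en-1-yl)oxetane
Product: 7 3-[(2R)-2-methyloxetan-2-yl]propanal, via ozonide 6 (not isolated)
Conditions: O3, CH2Cl2, −78 °C; then Me2S, −78 °C to rt
Reagents that add atoms: ozone, [O-][O+]=O
Why: Ozonolysis with reductive work-up should cleave the only alkene to the aldehyde (future C3), the oxetane being inert to ozone and dimethyl sulfide.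

Step 4
Reactants: 7 3-[(2R)-2-methyloxetan-2-yl]propanal
Product: 9 (3R,4S)-4-methyl-1-[(2R)-2-methyloxetan-2-yl]hex-5-en-3-ol, via diisopinocampheylborinate 8 (not isolated)
Conditions: (E)-but-2-ene, KOtBu, n-BuLi, THF, −78 to −45 °C; (−)-B-methoxydiisopinocampheylborane [from (+)-α-pinene], −78 °C; BF3·OEt2; then 7, −78 °C; NaOH, H2O2, 0 °C to rt
Reagents that add atoms: (E)-but-2-ene, C/C=C/C
Why: Brown asymmetric crotylboration through a closed chair transition state, in which the (+)-α-pinene-derived ligands should direct attack to the Si face of the aldehyde (carbinol R) and the E geometry of the crotyl unit fixes the anti relationship to the new methyl-bearing centre (S, future C2), the remote oxetane centre having no influence.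

Step 5
Reactants: 9 (3R,4S)-4-methyl-1-[(2R)-2-methyloxetan-2-yl]hex-5-en-3-ol
Product: 10 (3R,4S)-4-methyl-1-[(2R)-2-methyloxetan-2-yl]hex-5-en-3-yl methanesulfonate
Conditions: MsCl, Et3N, CH2Cl2, 0 °C
Reagents that add atoms: methanesulfonyl chloride, CS(=O)(=O)Cl
Why: Sulfonylation of the secondary alcohol with retention turns the future C3 into an electrophile and removes the hydroxyl group that could otherwise open the oxetane in the next step.

Step 6
Reactants: 10 (3R,4S)-4-methyl-1-[(2R)-2-methyloxetan-2-yl]hex-5-en-3-yl methanesulfonate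
Product: 11 (3S,6R,7S)-3-hydroperoxy-1-hydroxy-3,7-dimethylnon-8-en-6-yl methanesulfonate
Conditions: H2O2 (anhydrous, in Et2O, 10 equiv), TMSOTf (0.2 equiv), Et2O, −78 to −20 °C
Reagents that add atoms: hydrogen peroxide, OO
Why: Lewis-acid-promoted perhydrolysis of a 2,2-disubstituted oxetane, in which H2O2 should open the silyl-activated ring at the tertiary carbon in an SN2-like manner with inversion and so turn the bought (R)-carbinol centre into the (S)-configured tertiary hydroperoxide of C6, the mesylate and the vinyl group being inert at low temperature.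

Step 7
Reactants: 11 (3S,6R,7S)-3-hydroperoxy-1-hydroxy-3,7-dimethylnon-8-en-6-yl methanesulfonate
Product: 12 2-[(3S,6S)-6-[(2S)-but-3-en-2-yl]-3-methyl-1,2-dioxan-3-yl]ethan-1-ol
Conditions: KOtBu (1.05 equiv), 18-crown-6, THF, 0 °C
Reagents that add atoms: none
Why: Intramolecular alkylation of a hydroperoxide (6-exo-tet SN2), in which the weakly basic but highly nucleophilic peroxy anion should displace the secondary mesylate with inversion, setting C3 (S) syn to the C2 methyl group and closing the 1,2-dioxane with the C3 side chain trans to the C6 arm.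

Step 8
Reactants: 12 2-[(3S,6S)-6-[(2S)-but-3-en-2-yl]-3-methyl-1,2-dioxan-3-yl]ethan-1-ol
Product: 13 2-[(3S,6S)-6-[(2S)-but-3-en-2-yl]-3-methyl-1,2-dioxan-3-yl]acetaldehyde
Conditions: Dess–Martin periodinane, NaHCO3, CH2Cl2, 0 °C to rt
Reagents that add atoms: none
Why: Dess–Martin oxidation of the primary alcohol to the aldehyde under buffered, non-reducing conditions should leave the O–O bond and the alkene untouched.

Step 9
Reactants: 13 2-[(3S,6S)-6-[(2S)-but-3-en-2-yl]-3-methyl-1,2-dioxan-3-yl]acetaldehyde
Product: 15 3-[(3S,6S)-6-[(2S)-but-3-en-2-yl]-3-methyl-1,2-dioxan-3-yl]propanal, via methyl enol ether 14 (not isolated)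
Conditions: (methoxymethyl)triphenylphosphonium chloride, KN(SiMe3)2, THF, −78 to 0 °C; then 2 M HCl, THF, rt
Reagents that add atoms: (methoxymethyl)triphenylphosphonium chloride, COC[P+](c1ccccc1)(c1ccccc1)c1ccccc1.[Cl-]; water, O
Why: Wittig one-carbon homologation, in which the methoxymethylene ylide should add to the aldehyde at low temperature faster than it deprotonates it and acid hydrolysis of the enol ether unveils the C9 aldehyde without touching the peroxide or the vinyl group.

Step 10
Reactants: 16 isobutyric acid, 17 2-(3-chloropropyl)-2-methyl-1,3-dioxolane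
Product: 19 2,2-dimethyl-6-oxoheptanoic acid, via ketal acid 18 (not isolated)
Conditions: LiN(iPr)2 (2.2 equiv), THF, 0 °C to rt; 17, NaI (cat.), 45 °C; then 3 M HCl, rt
Reagents that add atoms: water, O
Why: Creger alkylation, in which the dianion of isobutyric acid is alkylated at carbon by the primary halide to build the quaternary C10 and the acidic work-up hydrolyses the dioxolane to the methyl ketone.

Step 11
Reactants: 19 2,2-dimethyl-6-oxoheptanoic acid
Product: 20 1,3-dioxoisoindolin-2-yl 2,2-dimethyl-6-oxoheptanoate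
Conditions: N-hydroxyphthalimide, N,N'-diisopropylcarbodiimide, DMAP (cat.), CH2Cl2, rt
Reagents that add atoms: N-hydroxyphthalimide, O=C1c2ccccc2C(=O)N1O
Why: Carbodiimide (Steglich-type) esterification should give the redox-active ester even from the hindered acid, with DMAP as acyl-transfer catalyst.

Step 12
Reactants: 15 3-[(3S,6S)-6-[(2S)-but-3-en-2-yl]-3-methyl-1,2-dioxan-3-yl]propanal, 20 1,3-dioxoisoindolin-2-yl 2,2-dimethyl-6-oxoheptanoate
Product: 21 1-[(3S,6S)-6-[(2S)-but-3-en-2-yl]-3-methyl-1,2-dioxan-3-yl]-4,4-dimethylnonane-3,8-dione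
Conditions: 3-neopentyl-5,6,7,8-tetrahydro-4H-cyclohepta[d]thiazol-3-ium bromide (10 mol %), Cs2CO3 (20 mol %), 20 (1.5 equiv), DMSO, 60 °C
Reagents that add atoms: none
Why: The carbene adds to aldehyde 15 to give a Breslow intermediate whose enolate transfers one electron to ester 20; loss of phthalimide anion and CO2 gives the tertiary C10 radical, which combines with the persistent carbene-bound ketyl radical at C9, and collapse of the resulting alkoxide releases ketone 21 and the carbene. The closest known reaction type is the N-heterocyclic-carbene-catalysed decarboxylative radical coupling of aliphatic aldehydes with tertiary alkyl N-acyloxyphthalimides, a radical acylation that gives α-quaternary dialkyl ketones. No ring is closed and no stereocentre is formed, and C2, C3 and C6 carry no hydrogen that the catalytic carbonate could remove. The step needs cross-coupling instead of homo-coupling, aldol or benzoin reaction, which the persistence of the ketyl radical, the bulk of the tertiary radical and the bulky N-neopentyl carbene should secure. It also needs electron transfer to the ester and not to the O–O bond, which the much easier reduction of the phthalimide ester and the absence of any metal reductant should secure. The remote methyl ketone and the terminal vinyl group are poor partners for both the carbene and the tertiary radical and should stay as they are.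

Step 13
Reactants: 21 1-[(3S,6S)-6-[(2S)-but-3-en-2-yl]-3-methyl-1,2-dioxan-3-yl]-4,4-dimethylnonane-3,8-dione
Product: 23 methyl (2R)-2-[(3S,6S)-6-(4,4-dimethyl-3,8-dioxononyl)-6-methyl-1,2-dioxan-3-yl]propanoate (diacarperoxide C), via methoxy hydroperoxide 22 (not isolated)
Conditions: O3, NaOH (2.5 M in MeOH, 5 equiv), CH2Cl2/MeOH, −78 °C; then aqueous NH4Cl
Reagents that add atoms: ozone, [O-][O+]=O; methanol, CO
Why: Marshall ozonolysis in basic methanol, in which the carbonyl oxide from the vinyl group is trapped by methanol and base-induced dehydration should give the methyl ester directly at −78 °C, so the labile β-peroxy aldehyde is never set free and C2 keeps its spatial arrangement (its descriptor changes from S to R only through the priority change).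

Compound list
1 | (R)-(−)-linalool, (3R)-3,7-dimethylocta-1,6-dien-3-ol | C=C[C@](C)(O)CCC=C(C)C | starting material
2 | bis(9-borabicyclo[3.3.1]nonan-9-yl) adduct of 1 (boron on C1 and on the tertiary oxygen) | C(C[C@](C)(OB1C2CCCC1CCC2)CCC=C(C)C)B1C2CCCC1CCC2 | intermediate
3 | (3R)-3,7-dimethyloct-6-ene-1,3-diol | OCC[C@](C)(O)CCC=C(C)C | intermediate
4 | (3R)-3-hydroxy-3,7-dimethyloct-6-en-1-yl 4-methylbenzenesulfonate | Cc1ccc(cc1)S(=O)(=O)OCC[C@](C)(O)CCC=C(C)C | intermediate
5 | (2R)-2-methyl-2-(4-methylpent-3-en-1-yl)oxetane | C[C@@]1(CCC=C(C)C)CCO1 | intermediate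
6 | (2R)-2-[2-(5,5-dimethyl-1,2,4-trioxolan-3-yl)ethyl]-2-methyloxetane (ozonide) | C[C@@]1(CCC2OOC(C)(C)O2)CCO1 | intermediate
7 | 3-[(2R)-2-methyloxetan-2-yl]propanal | C[C@@]1(CCC=O)CCO1 | intermediate
8 | O-diisopinocampheylboryl ether of 9 | C=C[C@H](C)[C@H](OB([C@@H]2C[C@@H]3C[C@H]([C@H]2C)C3(C)C)[C@@H]2C[C@@H]3C[C@H]([C@H]2C)C3(C)C)CC[C@]1(C)CCO1 | intermediate
9 | (3R,4S)-4-methyl-1-[(2R)-2-methyloxetan-2-yl]hex-5-en-3-ol | C=C[C@H](C)[C@H](O)CC[C@]1(C)CCO1 | intermediate
10 | (3R,4S)-4-methyl-1-[(2R)-2-methyloxetan-2-yl]hex-5-en-3-yl methanesulfonate | C=C[C@H](C)[C@H](OS(C)(=O)=O)CC[C@]1(C)CCO1 | intermediate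
11 | (3S,6R,7S)-3-hydroperoxy-1-hydroxy-3,7-dimethylnon-8-en-6-yl methanesulfonate | C=C[C@H](C)[C@H](OS(C)(=O)=O)CC[C@](C)(OO)CCO | intermediate
12 | 2-[(3S,6S)-6-[(2S)-but-3-en-2-yl]-3-methyl-1,2-dioxan-3-yl]ethan-1-ol | C=C[C@H](C)[C@@H]1CC[C@@](C)(CCO)OO1 | intermediate
13 | 2-[(3S,6S)-6-[(2S)-but-3-en-2-yl]-3-methyl-1,2-dioxan-3-yl]acetaldehyde | C=C[C@H](C)[C@@H]1CC[C@@](C)(CC=O)OO1 | intermediate
14 | (3S,6S)-6-[(2S)-but-3-en-2-yl]-3-(3-methoxyprop-2-en-1-yl)-3-methyl-1,2-dioxane (E/Z mixture) | C=C[C@H](C)[C@@H]1CC[C@@](C)(CC=COC)OO1 | intermediate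
15 | 3-[(3S,6S)-6-[(2S)-but-3-en-2-yl]-3-methyl-1,2-dioxan-3-yl]propanal | C=C[C@H](C)[C@@H]1CC[C@@](C)(CCC=O)OO1 | intermediate
16 | isobutyric acid (2-methylpropanoic acid) | CC(C)C(=O)O | starting material
17 | 2-(3-chloropropyl)-2-methyl-1,3-dioxolane | CC1(CCCCl)OCCO1 | starting material
18 | 2,2-dimethyl-5-(2-methyl-1,3-dioxolan-2-yl)pentanoic acid | CC1(CCCC(C)(C)C(=O)O)OCCO1 | intermediate
19 | 2,2-dimethyl-6-oxoheptanoic acid | CC(=O)CCCC(C)(C)C(=O)O | intermediate
20 | 1,3-dioxoisoindolin-2-yl 2,2-dimethyl-6-oxoheptanoate | CC(=O)CCCC(C)(C)C(=O)ON1C(=O)c2ccccc2C1=O | intermediate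
21 | 1-[(3S,6S)-6-[(2S)-but-3-en-2-yl]-3-methyl-1,2-dioxan-3-yl]-4,4-dimethylnonane-3,8-dione | C=C[C@H](C)[C@@H]1CC[C@@](C)(CCC(=O)C(C)(C)CCCC(C)=O)OO1 | intermediate
22 | methoxy hydroperoxide from ozonolysis of 21 in methanol (C1 bears OMe and OOH) | COC(OO)[C@H](C)[C@@H]1CC[C@@](C)(CCC(=O)C(C)(C)CCCC(C)=O)OO1 | intermediate
23 | methyl (2R)-2-[(3S,6S)-6-(4,4-dimethyl-3,8-dioxononyl)-6-methyl-1,2-dioxan-3-yl]propanoate (diacarperoxide C) | COC(=O)[C@H](C)[C@@H]1CC[C@@](C)(CCC(=O)C(C)(C)CCCC(C)=O)OO1 | target

Total step count: 13. Longest linear sequence: 11 steps (steps 1–9, 12 and 13, from (R)-(−)-linalool).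

Steps most likely to fail

Step 12. The α-unbranched aldehyde may be lost to aldol or benzoin self-condensation, the Breslow enolate may reduce the O–O bond by single-electron transfer, or the tertiary radical may escape the radical pair and disproportionate. The fallback sets out from 15 and returns at 21. Aldehyde 15 is oxidised (NaClO2, NaH2PO4, 2-methylbut-2-ene, t-BuOH/H2O) to 3-[(3S,6S)-6-[(2S)-but-3-en-2-yl]-3-methyl-1,2-dioxan-3-yl]propanoic acid F1. Commercial 6-methylhept-5-en-2-one is hydrobrominated in the Markovnikov sense (HBr in AcOH, 0 °C) to 6-bromo-6-methylheptan-2-one F2. F1 and F2 are then joined at the same C9–C10 bond by nickel-catalysed reductive acylation of the tertiary alkyl bromide with the mixed anhydride formed in the flask (Ni(acac)2, 4,4'-di-tert-butyl-2,2'-bipyridine, Zn, MgCl2, Boc2O, DMA, rt), which gives 21. Zinc could also reduce the O–O bond, so this fallback carries its own risk.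

Step 6. Ionisation of the activated oxetane may erode the configuration at C6 through an SN1-like opening, or may divert it to elimination. The fallback reverses the order of the two C–O bond formations, sets out from 10 and returns at 12, so it replaces steps 6 and 7. The mesylate of 10 is displaced with inversion at C3 by 2-methoxyprop-2-yl hydroperoxide (CsOH, DMF, 0 °C) to give (2R)-2-[(3S,4S)-3-[(2-methoxypropan-2-yl)peroxy]-4-methylhex-5-en-1-yl]-2-methyloxetane F3. Mild acid (AcOH/H2O/THF) unmasks (2R)-2-[(3S,4S)-3-hydroperoxy-4-methylhex-5-en-1-yl]-2-methyloxetane F4. A Lewis acid (TMSOTf cat., CH2Cl2, −78 °C) then promotes intramolecular 6-exo opening of the oxetane at C6 by the hydroperoxide, a tighter SN2-like inversion, and gives 12.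

Step 13. Sodium methoxide may open the β-peroxy ester by retro-oxa-Michael elimination, epimerise C2 at the aldehyde stage, or trigger intramolecular aldol reaction of the 1,6-diketone. The fallback sets out from 21 and returns at 23. The vinyl group is cleaved under non-basic conditions (RuCl3 cat., NaIO4, CCl4/MeCN/H2O, rt) straight to (2R)-2-[(3S,6S)-6-(4,4-dimethyl-3,8-dioxononyl)-6-methyl-1,2-dioxan-3-yl]propanoic acid F5, the aldehyde being oxidised as it forms. Methylation with trimethylsilyldiazomethane (MeOH/toluene, 0 °C) then gives 23.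

Further compounds
F1 | step 12 | 3-[(3S,6S)-6-[(2S)-but-3-en-2-yl]-3-methyl-1,2-dioxan-3-yl]propanoic acid | C=C[C@H](C)[C@@H]1CC[C@@](C)(CCC(=O)O)OO1
F2 | step 12 | 6-bromo-6-methylheptan-2-one | CC(=O)CCCC(C)(C)Br
F3 | step 6 | (2R)-2-[(3S,4S)-3-[(2-methoxypropan-2-yl)peroxy]-4-methylhex-5-en-1-yl]-2-methyloxetane | C=C[C@H](C)[C@@H](OOC(C)(C)OC)CC[C@]1(C)CCO1
F4 | step 6 | (2R)-2-[(3S,4S)-3-hydroperoxy-4-methylhex-5-en-1-yl]-2-methyloxetane | C=C[C@H](C)[C@@H](OO)CC[C@]1(C)CCO1
F5 | step 13 | (2R)-2-[(3S,6S)-6-(4,4-dimethyl-3,8-dioxononyl)-6-methyl-1,2-dioxan-3-yl]propanoic acid | OC(=O)[C@H](C)[C@@H]1CC[C@@](C)(CCC(=O)C(C)(C)CCCC(C)=O)OO1
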